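5 questions stand here, and the ranking among the set-ups is the one that needs an argument.

| setting | south-east | south | noon | winter | dusk | summer |
|---|---|---|---|---|---|---|
| starting material | 0.80 M | 0.80 M | 0.80 M | 0.80 M | 0.80 M (fed, over 6.40 h) | 0.80 M |
| partner | 0.96 M | 1.9 M | 0.960 M | 0.960 M (fed, over 6.40 h) | 0.960 M | 0.960 M |
| protic impurity | 0.080 M | 0.080 M | 0.0800 M | 0.0800 M | 0.0800 M | 0.0800 M |
| remark | run made earlier | run made earlier | a single well-mixed tank run continuously and read at steady state, 8.0 h in it on average | a stirred flask in which partner is dosed at a steady rate over 6.40 h without added volume, worked up at 8.0 h | all but starting material at the start; starting material goes in evenly over 6.40 h, the run ends at 8.0 h | everything together in a closed stirred flask, run for 8.0 h |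
| time |  |  |  | 8.0 h | 8.0 h | 8.0 h |

- south-east (time / h: intermediate / %, target / %, starting material / %): 0.667: 67.1, 26.5, 0.3; 1.33: 49.0, 42.6, 0; 2.50: 31.9, 52.6, 0.3; 4.00: 23.1, 54.0, 0; 8.00: 14.3, 54.8, 0.2
- south (time / h: intermediate / %, target / %, starting material / %): 0.200: 61.4, 12.0, 24.2; 0.333: 63.0, 24.0, 10.4; 0.667: 46.1, 41.3, 0.5; 1.33: 23.8, 53.3, 0; 2.50: 9.5, 49.9, 0.6

(readings scatter by 0.5 percentage points)

- the set-up with the highest amount of intermediate at the outlet or at the end, in percent of the starting material put in ("none" if the first two lie within 2 percentage points) (noon / winter / dusk / summer / none)
- amount of intermediate at the outlet or at the end, in percent of the starting material put in, noon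
- amount of intermediate at the outlet or at the end, in percent of the starting material put in, winter
- amount of intermediate at the outlet or at the end, in percent of the starting material put in, dusk
- amount of intermediate at the outlet or at the end, in percent of the starting material put in, summer

In the south-east run the starting material has fallen to 0.3% by 0.667 h, so the later readings show a chain, as I take it: partner turns intermediate into target, then target into over-reaction product. Both steps carry partner, so when I divide the net rate of target by the rate of loss of intermediate, partner and time drop out. What remains is the selectivity factor, the second constant over the first, 0.353, read between 1.33 h and 2.50 h. The south run, with twice the partner, reads 0.341. If x is the intermediate as a fraction of what formed, target is x to the power of the factor, less x, over one less the factor. Partner spent per starting material that became intermediate is 2 times the loss of intermediate, less that target.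

The forecast gives noon: noon 36%, winter 25%, dusk 28%, summer 14.3%, noon because “backmixing keeps partner low and the outlet short of full conversion”.

Turned round: for summer to beat the tank, it must end above 36%. On my curve that means 0.759 partner spent per starting material, less than the 1.20 charged. But the south-east run, with the same charge, reads 31.9% of intermediate by 2.50 h and 14.3% by 8.00 h. So I stay with noon.

The flask gives noon: noon 34.2%, winter 22.8%, dusk 26.6%, summer 15.1%.

    starting material → intermediate (k = 0.00190 s⁻¹)
    partner + intermediate → target (k = 2.30 × 10⁻⁴ L mol⁻¹ s⁻¹)
    partner + target → over-reaction product (k = 8.20 × 10⁻⁵ L mol⁻¹ s⁻¹)
    starting material + protic impurity → quenched substrate (k = 7.60 × 10⁻⁴ L mol⁻¹ s⁻¹)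

In summer the starting material stands at 0% by 4.00 h, and partner, working on intermediate and target, falls to 8.15% of its charge by 8.00 h. The curve, fed with the final intermediate on the unquenched share, gives target 54.6% against 54.3%. With 0.38 M of partner, the ratio is 0.475, and two rounds of the balance give x as 55.3%, then 56.3%. That flask computes to 55.2%.

The earlier runs and the new flask were generated by integration with made-up constants; scatter was added.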